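A one-step picture has a single time constant and reads a plateau as forward and back rates coming level. When you asked for a quick number on the north-west flask, I tried a fork instead.

all flasks: precatalyst 2.5 mol%
- north-west: starting material 0.011 M; partner 1.3 equiv; the very flask that is asked about, followed so far
- north: starting material 0.017 M; partner 1.3 equiv; run made earlier
- flask: starting material 0.011 M; partner 1.30 equiv; time 12 d

- north-west (time / h: product / %): 3.00: 1.2; 8.00: 7.8; 15.0: 18.4; 25.0: 32.6
- north (time / d: product / %): 1.67: 59.7; 4.00: 63.1; 8.00: 64.2; 12.0: 63.5

(readings scatter by 0.5 percentage points)

1. why nothing more happens at 12 d, or that something still does (forward and back rates have come level / it is still moving / the partner has run out first / all of the starting material has reacted / no working catalyst is left)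
2. product at 12 d, in percent of the starting material charged

I followed one partner molecule and assumed two exits, like two drains on a tank: into product through the catalyst, or into a loss of its own. At fixed loading I let the catalyst drain scale with concentration and the loss stay unchanged. The north run stood near 63.6 % late on, and I counted one partner per product.

north share = 48.9 %; north odds = share ÷ (1 − share) = 0.958

flask odds = north odds × 0.011 M ÷ 0.017 M = 0.620

flask share = odds ÷ (1 + odds) = 38.3 %; product = share × 1.30 equiv = 49.7 %

That productive share, the fraction of charged partner that ends as product, was my quantity. The north run barely moved from 4.00 d to 12.0 d, so I answered that the north-west flask has stopped on its partner by 12 d.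

Your forecast said forward and back rates have come level and 56 %: “Its plateau therefore looks like an equilibrium, not catalyst death”. My figure was lower.

The simulation gave the partner has run out first and 47.6 %.

    partner + precatalyst → free catalyst + spent reagent (k = 0.0880 M⁻¹ min⁻¹)
    catalyst intermediate B → free catalyst + product (k = 0.170 min⁻¹)
    partner + free catalyst → catalyst intermediate A (k = 3.40 M⁻¹ min⁻¹)
    partner → decomposed reagent (k = 5.90 × 10⁻⁴ min⁻¹)
    starting material + catalyst intermediate A → catalyst intermediate B (k = 26.0 M⁻¹ min⁻¹)

The north-west flask ended with 0 % of its partner and 52 % of its starting material, although the partner was the charge in excess at 1.30 equiv. The partner's decomposition is the main reason for that remainder: without that step the simulated run converts 100 % of the starting material, against 47.6 %. Product took 36.6 % of the charged partner, beside my 38.3 %. For the neighbour charged with 0.780 equiv of partner, that share gave 29.9 %; the computed product was 24.4 %.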